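The constants are those of an exercise, and the outcome is calculated.

The product of this catalytic round also holds its catalyst back: it pushes catalyst intermediate C up from free catalyst, and pairs of C fall into the resting dimer. So the question for these flasks is how much product each can make before that pairing costs it turnovers.

common to all: substrate 0.16 M; reagent 3.00 equiv; free catalyst 2 mol%; time 50 min

|  | remark | temperature |
|---|---|---|
| grey | at 70 °C until 25 min, from then on at 100 °C |  |
| red |  | 70 °C |
| amber |  | 100 °C |

- the flask that comes out highest in amount of product, in percent of the substrate charged, or "all alike" when all lie within 1.5 percentage points (grey / red / amber / all alike)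
- product at the end, in percent of the substrate charged, grey
- product at the end, in percent of the substrate charged, red
- product at the end, in percent of the substrate charged, amber

    substrate + free catalyst ⇌ catalyst intermediate A (K1 = 5.6 M⁻¹, k1 = 2.9 M⁻¹ min⁻¹, Ea1 = 58.0 kJ mol⁻¹, ΔH1 = −57.0 kJ mol⁻¹)
    reagent + catalyst intermediate A ⇌ catalyst intermediate B (K2 = 5.3 M⁻¹, k2 = 2.3 M⁻¹ min⁻¹, Ea2 = 76.0 kJ mol⁻¹, ΔH2 = 30.0 kJ mol⁻¹)
    catalyst intermediate B → by-product + catalyst intermediate C (k3 = 1.3 min⁻¹, Ea3 = 98.0 kJ mol⁻¹)
    catalyst intermediate C ⇌ free catalyst + product (K4 = 0.43 M, k4 = 12 min⁻¹, Ea4 = 84.0 kJ mol⁻¹, ΔH4 = −13.0 kJ mol⁻¹)
    2 catalyst intermediate C ⇌ resting dimer, settled at all times (K5 = 10000 M⁻¹, ΔH5 = 13.0 kJ mol⁻¹)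
    free catalyst + by-product ⇌ idle complex, settled at all times (K6 = 3.4 M⁻¹, ΔH6 = −59.0 kJ mol⁻¹)
    (constants at 70 °C)

- percentages count the substrate that a species holds: one resting dimer counts as two
- by-product is meant together with its idle complex
- where a step has two of a species, its rate is k times that concentration squared, and two are used at each turn
- the constants hold at 70 °C; other temperatures follow from the activation energies and enthalpies

I reckon the dimer as a correction to a plain count of turnovers. With substrate and reagent held at their charges, the steady round at 70 °C has 0.637 of intermediate B per intermediate A and 0.345 of A per free catalyst, which makes a turnover frequency per catalyst of 0.182 min⁻¹. Each constant at 100 °C carries a power of 8.5, the factor by which step 2 speeds up between the two temperatures, the exponent being the constant's activation energy or enthalpy over the activation energy of step 2. That gives 0.424 of B per A and 0.108 of A per free catalyst, hence a turnover frequency of 0.819 min⁻¹, which is 4.50 times the cold figure. Turnover frequency times loading times time gives the unhindered yield D: 0.182 for red, 0.819 for amber, and 0.501 for grey, counted over its cold and its hot stretch.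

Now the dimer. If product and free catalyst balance C, the dimer's catalyst over free catalyst at full conversion and full free catalyst is Π, which is 8.86 cold and 26.6 hot. Where the dimer dominates, free catalyst falls inversely with product, so the square of the yield grows linearly with time, not the yield itself. Folding this together, D times the root of Π over twice the sum of the working forms per free catalyst comes to 1.83 in amber, and I call this the parking number N. N is the squared ratio of unhindered yield to dimer-limited yield. Red has 0.174, below one, so there the dimer is a correction. Amber stands above one, so there the dimer is no small correction, and grey, reckoned with the hot constants, has 1.12.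

One number is not enough, though, since N says how hard the brake is and not how far the flask has gone, and substrate loss brakes too. I take that crudely as one plus D, whose square in amber is 3.31, larger than N. Adding the brakes in squares, the yield is D divided by the root of N plus the square of one plus D. This gives grey 27.3%, red 14.6%, amber 36.1%, and the highest is amber.

The forecast says amber, with grey 29% (23% to 35%), red 15% (12% to 19%) and amber 37% (30% to 45%), on the ground that “the longest time hot wins”.

The simulation gives grey 27.6%, red 14.7%, amber 36.5%, so amber comes highest.

Amber's N is 1.83, and a neighbouring flask is amber with 8 mol% of free catalyst. In my reckoning its loading multiplies D by 4.00 and N by that factor times its root, so D is 3.28 and N is 14.6, which gives a yield of 57.2%. The simulated neighbour reaches 52.8%, with the resting dimer at 77.4% of the catalyst, more than the 50.6% in amber, and its product stands above its substrate, which is at 40.6%.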